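(The runs stem from a simulated flask from invented constants; the scatter is artificial.)

I had to say which flask, Friday's dilute one or Tuesday's, holds more product at the end, counted in percent of its own substrate charge.

| flask | substrate | reagent | initiator | remark | time |
|---|---|---|---|---|---|
| red | 0.020 M | 0.0041 M | 100 µM | run made earlier |  |
| teal | 0.020 M | 0.010 M | 100 µM | run made earlier |  |
| blue | 0.020 M | 0.022 M | 100 µM | run made earlier |  |
| amber | 0.011 M | 0.019 M | 100 µM | run made earlier |  |
| Friday's | 0.0050 M | 0.00500 M | 100 µM |  | 2.5 min |
| Tuesday's | 0.020 M | 0.0190 M | 100 µM |  | 2.5 min |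

- red (time / min: product / %): 0.200: 1.4; 0.667: 6.8; 1.33: 16.2; 2.00: 19.7; 2.50: 20.1
- teal (time / min: product / %): 0.500: 8.6; 1.00: 25.5; 1.50: 40.5; 2.00: 46.7; 2.50: 49.0
- blue (time / min: product / %): 0.200: 2.8; 0.667: 24.8; 1.33: 53.0; 2.00: 68.2; 2.50: 76.4
- amber (time / min: product / %): 0.500: 20.0; 1.00: 45.8; 1.50: 63.0; 2.00: 73.0; 2.50: 80.3

(scatter of a reading: 0.5 percentage points)

1. which one finishes higher in amount of product, in percent of the substrate charged ("neither" within 2 percentage points) (Friday's / Tuesday's / neither)
2. amount of product at the end, in percent of the substrate charged, Friday's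
3. amount of product at the end, in percent of the substrate charged, Tuesday's



I began with the balance of reagent, the limiting reagent in Tuesday's flask, since c_reagent is 0.0190 M against 0.020 M of substrate. The red run levelled at 20.1 % and the teal run reached 49.0 %, with charges of 20.5 % and 50.0 % of the substrate, so I took reagent and product to go one for one. The reagent ceiling, c_reagent/c_substrate as charged, is then 95.0 % for Tuesday's flask and 100 % for Friday's, and product equals ceiling times the share of reagent spent.

At the last reading that share was 98.0 % in the teal run and 69.5 % in the blue run. Interpolating on the reagent charge gave Tuesday's flask 76.6 %, hence 72.8 % product. The same line, read at Friday's ratio, gave 74.2 %, hence 74.2 %.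

The weak link was carrying that line to a quarter of the substrate. The amber run had less substrate and less reagent than the blue run, yet its last reading stood higher in percent of its substrate charge, 80.3 % against 76.4 %. Its ratio of reagent to substrate is higher too, so this was a judgement and no proof, but I gave Friday's flask Tuesday's share. That made 76.6 %, a gap of 3.8 percentage points against a margin of 2 points, and I expected Friday's to win.

The forecast differed: neither, with 74 % (67 % to 80 %) for Friday's and 72 % (68 % to 76 %) for Tuesday's, holding that “fractional conversion depends mainly on” the ratio of reagent to substrate, not on absolute concentration.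

The flasks gave 81.3 % for Friday's and 75.1 % for Tuesday's, so Friday's finished higher.

    initiator → 2 initiating radical (k = 1.26 × 10⁻⁵ s⁻¹)
    2 second chain carrier → ended chains (k = 2.80 × 10⁶ M⁻¹ s⁻¹)
    substrate + initiating radical → capped initiator + first chain carrier (k = 8.62 × 10⁶ M⁻¹ s⁻¹)
    substrate + second chain carrier → by-product + first chain carrier (k = 7.02 × 10⁵ M⁻¹ s⁻¹)
    substrate + by-product ⇌ idle adduct, settled at all times (K = 54.0 M⁻¹)
    reagent + first chain carrier → product + second chain carrier (k = 2.08 × 10⁵ M⁻¹ s⁻¹)

In Tuesday's flask, reagent with first chain carrier and substrate with second chain carrier ran in step, each with half its turnover done by 0.979 min, while idle adduct held 14.0 % of the substrate at 1.25 min, against 5.37 % in Friday's flask. By 2.5 min, Friday's flask had spent 81.3 % of its reagent and Tuesday's 79.0 %, and at 25.0 min Tuesday's stood at 95.0 %, its ceiling of 95.0 %. Tuesday's neighbour with 0.0047 M of reagent has a ceiling of 23.5 % and ended at 23.4 %.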